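The trap in this scheme is to read target as the end of the line, when target is also a reagent for the substrate that made it.

    catalyst intermediate B ⇌ free catalyst + target (K1 = 2.5 M, k1 = 0.064 s⁻¹)
    substrate + free catalyst ⇌ catalyst intermediate A (K2 = 32 M⁻¹, k2 = 0.58 M⁻¹ s⁻¹)
    2 free catalyst → spent catalyst (k3 = 0.83 M⁻¹ s⁻¹)
    substrate + target → side product (k4 = 0.013 M⁻¹ s⁻¹)
    free catalyst + added ligand ⇌ idle complex, settled at all times (K5 = 110 M⁻¹)
    catalyst intermediate A → catalyst intermediate B (k6 = 0.092 s⁻¹)

| setting | Monday's | Saturday's | Sunday's |
|---|---|---|---|
| substrate | 0.083 M | 0.083 M (fed, over 2.50 h) | 0.083 M |
| free catalyst | 4.1 mM | 4.1 mM | 4.1 mM |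
| added ligand | 5.3 mM | 5.3 mM | 5.3 mM |
| remark | a single well-mixed tank run continuously and read at steady state, 2.5 h in it on average | a stirred flask in which substrate is dosed at a steady rate over 2.50 h without added volume, worked up at 2.5 h | everything together in a closed stirred flask, run for 2.5 h |
| time |  | 2.5 h | 2.5 h |
- the set-up with the highest share of target in all that became target or side product, at the outlet or at the end ("none" if the first two lie within 2 percentage points) (Monday's / Saturday's / Sunday's / none)
- share of target in all that became target or side product, at the outlet or at the end, Monday's
- share of target in all that became target or side product, at the outlet or at the end, Saturday's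
- share of target in all that became target or side product, at the outlet or at the end, Sunday's
- percentages count the substrate that a species holds: one side product counts as two
- two of one species on the left: rate k times its square, two consumed each time
- the stated concentrations are those of everything mixed, before any reaction; amounts are the same in each set-up
- the feed brings no volume worth counting
- run time (Saturday's): 2.5 h

Target is made along a route: substrate and free catalyst form catalyst intermediate A, A turns into catalyst intermediate B, and B releases target and free catalyst. The third line takes catalyst away: at the charge, its first half-life by this step alone is 0.0408 h, shorter than the run. The fourth line is the one I follow. Under standing substrate, target decays pseudo-first-order, so I define w, the rate constant of this line times the run time, which is the natural-log fall of target per molar of substrate, 117 M⁻¹. At the charge, x = w[substrate] is 9.71, or 4.22 powers of ten, and target's half-life by this step alone is 0.18 h, shorter than 2.5 h.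

So Monday's tank, with 2.5 h in it on average, makes 1 side product for every 1/x target leaving, and since a side product counts as two, its share is 1/(1+2x). At the charged substrate that gives 4.90 %; the tank's substrate stands lower, by an amount I do not reckon. Saturday's dosing lasts 2.50 h, longer than the catalyst's half-life, so I place it last. In Sunday's flask the forward half-life of substrate, 0.081 h with the catalyst held at its charge, is twice the catalyst's but shorter than Saturday's dosing time, so I place Sunday's first, and the tank between as a guess.

The forecast picks Sunday's, because “high substrate early (batch) gets the most turnovers before it dies”, with 18.5 % (15 % to 23 %), 13 % (9 % to 18 %) and 28 % (23 % to 33 %).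

The simulation gives Sunday's as best, at 22.7 %, below the forecast's figure, with Monday's at 18.6 % and Saturday's at 12.6 %. Monday's tank holds substrate at 0.0187 M. There x is 2.19, or 0.951 powers of ten, and 1/(1+2x) is 18.6 %. In Saturday's flask, w times the highest substrate, 0.0456 M, is 5.34, or 2.32 powers of ten, and target ends at 5.68 % of the charge.

(The constants used here are assumed, and the outcome is calculated.)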